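**Plan**

1. Retrosynthesis (ring A = phenol ring ether-linked to the meta-phenylene ring B; ring C = para-phenylene; ring D = phenol ring ether-linked to ring C): cut first the aryl ether bond between the ring C oxygen and ring D, which opens the 20-membered macrocycle; then both CH2–CH2 bridges, back to aryl–alkyne bonds (ring B–C≡C–ring C and ring A–C≡C–ring D); last the ring B–O–ring A ether.
2. Forward: SNAr ether (rings A and B) → Sonogashira (ring C) → aldehyde to terminal alkyne → Sonogashira (ring D) → one hydrogenation that makes both bridges and frees the ring C phenol and the ring D o-aminophenol → diazotisation → macrocyclisation (the only ring formed) → O-demethylation.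
3. Enabling feature: in ring D the ether carbon is ortho to the carbon bearing the free hydroxyl. These two carbons and that oxygen can be redrawn as the 2-diazo ketone unit of an o-quinone diazide, so the ether carbon becomes a carbene carbon. O–H insertion by the ring C phenol then makes the ether bond and restores the ring D phenol, and N2 is the only helper that leaves.
4. Stereochemistry: none to set; the target has no stereocentre, and alkyne intermediates avoid E/Z isomers.

Key step: step 7

Remark: benzyl ether 7 (the O-benzyl derivative of 4-bromo-2-nitrophenol) is taken as a catalogue compound, as are 1, 2 and 4.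

**Route**

Step 1
Reactants: 1 3-iodophenol; 2 4-fluoro-3-methoxybenzaldehyde
Product: 3 4-(3-iodophenoxy)-3-methoxybenzaldehyde
Conditions: K2CO3, DMSO, 130 °C
Reagents that add atoms: none
Why: Nucleophilic aromatic substitution (SNAr): the para-formyl group stabilises the Meisenheimer adduct so that the phenoxide of 1 displaces fluoride, and the aryl iodide is inert without a metal catalyst.

Step 2
Reactants: 3 4-(3-iodophenoxy)-3-methoxybenzaldehyde; 4 1-(benzyloxy)-4-ethynylbenzene
Product: 5 4-(3-{[4-(benzyloxy)phenyl]ethynyl}phenoxy)-3-methoxybenzaldehyde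
Conditions: PdCl2(PPh3)2 (2 mol %), CuI (4 mol %), Et3N, THF, rt
Reagents that add atoms: none
Why: Sonogashira coupling: zerovalent palladium inserts into the aryl iodide at room temperature, and the aldehyde and benzyl ether are spectators.

Step 3
Reactants: 5 4-(3-{[4-(benzyloxy)phenyl]ethynyl}phenoxy)-3-methoxybenzaldehyde
Product: 6 1-(benzyloxy)-4-{[3-(4-ethynyl-2-methoxyphenoxy)phenyl]ethynyl}benzene
Conditions: Ohira–Bestmann reagent, K2CO3, MeOH/THF, 0 °C to rt
Reagents that add atoms: dimethyl (1-diazo-2-oxopropyl)phosphonate, COP(=O)(OC)C(=[N+]=[N-])C(C)=O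
Why: Seyferth–Gilbert homologation with the Ohira–Bestmann reagent turns an aromatic aldehyde into the terminal alkyne under mild carbonate base, which should leave the internal alkyne and the ethers untouched.

Step 4
Reactants: 6 1-(benzyloxy)-4-{[3-(4-ethynyl-2-methoxyphenoxy)phenyl]ethynyl}benzene; 7 1-(benzyloxy)-4-bromo-2-nitrobenzene
Product: 8 1-(benzyloxy)-4-{[4-(3-{[4-(benzyloxy)phenyl]ethynyl}phenoxy)-3-methoxyphenyl]ethynyl}-2-nitrobenzene
Conditions: Pd(PPh3)4 (5 mol %), CuI (5 mol %), Et3N, DMF, 70 °C
Reagents that add atoms: none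
Why: Sonogashira coupling of a terminal alkyne with an aryl bromide that the meta nitro group activates inductively; nitro group, benzyl ethers and the internal alkyne tolerate the conditions.

Step 5
Reactants: 8 1-(benzyloxy)-4-{[4-(3-{[4-(benzyloxy)phenyl]ethynyl}phenoxy)-3-methoxyphenyl]ethynyl}-2-nitrobenzene
Product: 9 2-amino-4-[2-(4-{3-[2-(4-hydroxyphenyl)ethyl]phenoxy}-3-methoxyphenyl)ethyl]phenol
Conditions: H2 (3 atm), 10% Pd/C, EtOAc/MeOH, rt; filtration under argon
Reagents that add atoms: none
Why: Catalytic hydrogenation and hydrogenolysis: one operation should saturate both alkynes to the CH2–CH2 bridges, reduce the nitro group to the amine and cleave both benzyl ethers, while the aryl methyl ether and the diaryl ether are stable.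

Step 6
Reactants: 9 2-amino-4-[2-(4-{3-[2-(4-hydroxyphenyl)ethyl]phenoxy}-3-methoxyphenyl)ethyl]phenol
Product: 10 6-diazo-4-[2-(4-{3-[2-(4-hydroxyphenyl)ethyl]phenoxy}-3-methoxyphenyl)ethyl]cyclohexa-2,4-dien-1-one (the ring D o-quinone diazide)
Conditions: t-BuONO (1.05 equiv), AcOH (cat.), THF, 0 °C, dark
Reagents that add atoms: tert-butyl nitrite, CC(C)(C)ON=O
Why: Diazotisation of an o-aminophenol: N-nitrosation and dehydration give the arenediazonium ion, which loses the acidic ortho-hydroxyl proton to form the neutral, isolable o-quinone diazide; the para-alkylated ring C phenol should not couple or be nitrosated under weakly acidic conditions where no phenoxide is present.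

Step 7
Reactants: 10 6-diazo-4-[2-(4-{3-[2-(4-hydroxyphenyl)ethyl]phenoxy}-3-methoxyphenyl)ethyl]cyclohexa-2,4-dien-1-one
Product: 11 ring A monomethyl ether of the target (macrocycle 12 with OMe in place of the ring A hydroxyl)
Conditions: Rh2(OAc)4 (5 mol %), 4 Å MS, ClCH2CH2Cl, 70 °C, syringe-pump addition of 10 over 12 h (final 1 mM), dark
Reagents that add atoms: none
Why: Proposed new method: Rh2(OAc)4 (divalent rhodium) binds the diazo carbon of 10, N2 leaves, and the electrophilic quinoid carbenoid at the carbon next to the ring D carbonyl is attacked by the ring C phenol oxygen; the rhodium-bound oxonium ylide then passes its proton to the dienone oxygen and releases the catalyst, so the aryl ether and the aromatic ring D phenol appear in the same event. The closest known reaction types are the rhodium-carbenoid O–H insertion of phenols and alcohols into cyclic 2-diazo ketones and 2-diazo-1,3-diketones and the carbene transfer from quinone diazides to rhodium in cyclopropanation and arene C–H arylation; an O–H insertion of a quinoid carbenoid used for macrocyclisation is the new element. The 20-membered ring is closed by an end-to-end intramolecular O–H insertion, a macrocyclisation without a competing ring size because ring C carries the only free hydroxyl. No stereocentre is formed. The step needs chemoselectivity for O–H insertion over arene attack and Wolff ring contraction and for ring closure over oligomerisation, which the fast reaction of rhodium carbenoids with O–H bonds, the methyl ether on ring A, the moderate temperature without light and the slow addition to about 1 mM should secure. The position of the new bond is fixed by the diazo carbon, which sits where the amino group of 9 was, ortho to the ring D oxygen and meta to the CH2–CH2 bridge.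

Step 8
Reactants: 11 ring A monomethyl ether of the target
Product: 12 target macrocyclic bis(bibenzyl) (CNP0329842.0)
Conditions: BBr3, CH2Cl2, −78 °C to rt; then H2O
Reagents that add atoms: none
Why: Lewis acid ether cleavage: BBr3 coordinates the methoxy oxygen and bromide removes the methyl group by SN2, while the diaryl ether bonds, with sp2 carbon on both sides, should not be cleaved.

**Compound list**

1 | 3-iodophenol | Oc1cccc(I)c1 | starting material
2 | 4-fluoro-3-methoxybenzaldehyde | COc1cc(C=O)ccc1F | starting material
3 | 4-(3-iodophenoxy)-3-methoxybenzaldehyde | COc1cc(C=O)ccc1Oc1cccc(I)c1 | intermediate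
4 | 1-(benzyloxy)-4-ethynylbenzene | C#Cc1ccc(OCc2ccccc2)cc1 | starting material
5 | 4-(3-{[4-(benzyloxy)phenyl]ethynyl}phenoxy)-3-methoxybenzaldehyde | COc1cc(C=O)ccc1Oc1cccc(c1)C#Cc1ccc(OCc2ccccc2)cc1 | intermediate
6 | 1-(benzyloxy)-4-{[3-(4-ethynyl-2-methoxyphenoxy)phenyl]ethynyl}benzene | COc1cc(C#C)ccc1Oc1cccc(c1)C#Cc1ccc(OCc2ccccc2)cc1 | intermediate
7 | 1-(benzyloxy)-4-bromo-2-nitrobenzene | [O-][N+](=O)c1cc(Br)ccc1OCc1ccccc1 | starting material
8 | 1-(benzyloxy)-4-{[4-(3-{[4-(benzyloxy)phenyl]ethynyl}phenoxy)-3-methoxyphenyl]ethynyl}-2-nitrobenzene | COc1cc(C#Cc2ccc(OCc3ccccc3)c(c2)[N+]([O-])=O)ccc1Oc1cccc(c1)C#Cc1ccc(OCc2ccccc2)cc1 | intermediate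
9 | 2-amino-4-[2-(4-{3-[2-(4-hydroxyphenyl)ethyl]phenoxy}-3-methoxyphenyl)ethyl]phenol | COc1cc(CCc2ccc(O)c(N)c2)ccc1Oc1cccc(c1)CCc1ccc(O)cc1 | intermediate
10 | 6-diazo-4-[2-(4-{3-[2-(4-hydroxyphenyl)ethyl]phenoxy}-3-methoxyphenyl)ethyl]cyclohexa-2,4-dien-1-one | COc1cc(CCC2=CC(=[N+]=[N-])C(=O)C=C2)ccc1Oc1cccc(c1)CCc1ccc(O)cc1 | intermediate
11 | ring A monomethyl ether of the target | COc1cc2ccc1Oc1cccc(c1)CCc1ccc(cc1)Oc1cc(ccc1O)CC2 | intermediate
12 | target macrocyclic bis(bibenzyl), no stereocentre | Oc1cc2ccc1Oc1cccc(c1)CCc1ccc(cc1)Oc1cc(ccc1O)CC2 | target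

**Step count**

Total steps: 8. Longest linear sequence: 8 (from 1 and 2 to 12).

**Steps most likely to fail**

1. Step 7 (proposed new method). Carbenoid formation from the aromatic diazonium-phenolate form of 10 may be slow. Thermal Wolff ring contraction, attack on the electron-rich arene rings or intermolecular O–H insertion (oligomerisation) could then overtake ring closure. The fallback uses known chemistry, an Ullmann macrocyclisation; it sets out from 6 and comes back at 12. Alkyne 6 is coupled at rt, selectively at the iodide, with 2-bromo-4-iodoanisole (PdCl2(PPh3)2, CuI, Et3N) to give the bromo bis-alkyne F1. Diimide (KO2CN=NCO2K, AcOH, pyridine/MeOH) saturates both alkynes without touching the aryl bromide or the benzyl ether and gives the bromo bis(bibenzyl) benzyl ether F2. BCl3 with pentamethylbenzene at −78 °C removes only the benzyl group and gives the bromo phenol F3. Intramolecular Ullmann ether synthesis (CuI, N,N-dimethylglycine, Cs2CO3, dioxane, 100 °C, high dilution) forms the same aryl ether bond and gives the macrocyclic dimethyl ether F4. BBr3 then cleaves both methyl ethers to give 12.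

2. Step 6. C-nitrosation or azo coupling at the free ring C phenol, or air oxidation of the electron-rich aminophenol, may compete with diazotisation. The fallback is a nitro-activated SNAr macrocyclisation in which the nitro group is afterwards turned into the hydroxyl; it sets out from 6 and comes back at 11. Sonogashira coupling of 6 with 4-bromo-2-fluoro-1-nitrobenzene gives the fluoronitro bis-alkyne F5. Diimide reduction as above gives the fluoronitro bis(bibenzyl) benzyl ether F6. BCl3 with pentamethylbenzene gives the fluoronitro phenol F7. K2CO3 in DMF at 2 mM closes the ring by displacement of the fluoride ortho to the nitro group and gives the nitro macrocycle F8. Hydrogenation (H2, Pd/C) gives the amino macrocycle F9, which has no free phenol. Diazotisation (NaNO2, aqueous H2SO4, 0 °C) gives the macrocyclic diazonium hydrogensulfate F10, which is hydrolysed in the same flask (Cu(NO3)2, Cu2O, water) to 11.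

3. Step 1. Fluoride displacement may be slow because the methoxy group ortho to fluorine feeds electron density into the ring that must accept the negative charge, and the aldehyde may decompose at the forcing temperature. The fallback is a Chan–Lam coupling with reversed polarity; it sets out from 1 and comes back at 3. Phenol 1 is coupled with (4-formyl-2-methoxyphenyl)boronic acid (Cu(OAc)2, pyridine, 4 Å MS, CH2Cl2, air, rt), which leaves the aryl iodide intact and gives 3 directly; no further compound arises (F0).

**Further compounds**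

F1 | step 7 | 2-bromo-1-methoxy-4-{[4-(3-{[4-(benzyloxy)phenyl]ethynyl}phenoxy)-3-methoxyphenyl]ethynyl}benzene | COc1cc(C#Cc2ccc(OC)c(Br)c2)ccc1Oc1cccc(c1)C#Cc1ccc(OCc2ccccc2)cc1
F2 | step 7 | 2-bromo-1-methoxy-4-{2-[4-(3-{2-[4-(benzyloxy)phenyl]ethyl}phenoxy)-3-methoxyphenyl]ethyl}benzene | COc1cc(CCc2ccc(OC)c(Br)c2)ccc1Oc1cccc(c1)CCc1ccc(OCc2ccccc2)cc1
F3 | step 7 | 4-[2-(3-{4-[2-(3-bromo-4-methoxyphenyl)ethyl]-2-methoxyphenoxy}phenyl)ethyl]phenol | COc1cc(CCc2ccc(OC)c(Br)c2)ccc1Oc1cccc(c1)CCc1ccc(O)cc1
F4 | step 7 | dimethyl ether of the target (OMe on ring A and on ring D) | COc1cc2ccc1Oc1cccc(c1)CCc1ccc(cc1)Oc1cc(ccc1OC)CC2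
F5 | step 6 | 4-{[4-(3-{[4-(benzyloxy)phenyl]ethynyl}phenoxy)-3-methoxyphenyl]ethynyl}-2-fluoro-1-nitrobenzene | COc1cc(C#Cc2ccc(c(F)c2)[N+]([O-])=O)ccc1Oc1cccc(c1)C#Cc1ccc(OCc2ccccc2)cc1
F6 | step 6 | 4-{2-[4-(3-{2-[4-(benzyloxy)phenyl]ethyl}phenoxy)-3-methoxyphenyl]ethyl}-2-fluoro-1-nitrobenzene | COc1cc(CCc2ccc(c(F)c2)[N+]([O-])=O)ccc1Oc1cccc(c1)CCc1ccc(OCc2ccccc2)cc1
F7 | step 6 | 4-[2-(3-{4-[2-(3-fluoro-4-nitrophenyl)ethyl]-2-methoxyphenoxy}phenyl)ethyl]phenol | COc1cc(CCc2ccc(c(F)c2)[N+]([O-])=O)ccc1Oc1cccc(c1)CCc1ccc(O)cc1
F8 | step 6 | macrocycle 11 with NO2 in place of the ring D hydroxyl | COc1cc2ccc1Oc1cccc(c1)CCc1ccc(cc1)Oc1cc(ccc1[N+]([O-])=O)CC2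
F9 | step 6 | macrocycle 11 with NH2 in place of the ring D hydroxyl | COc1cc2ccc1Oc1cccc(c1)CCc1ccc(cc1)Oc1cc(ccc1N)CC2
F10 | step 6 | diazonium hydrogensulfate of F9 | COc1cc2ccc1Oc1cccc(c1)CCc1ccc(cc1)Oc1cc(ccc1[N+]#N)CC2.OS(=O)(=O)[O-]
F0 | step 1 | none | none
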